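Labdane numbering is used (C4 bears CH3/CH2OAc, C5–C10 is the ring fusion, C8 carries the exocyclic methylene, C9 the side chain). The route rests on disconnecting ring B at C5–C10 and C6–C7. These bonds flank C5–C6, so ring B is the adduct of a C5=C6 enal dienophile and a C7=C8–C9=C10 2-silyloxy diene, whose enol ether is the masked C8 methylene. Because C1–C4 tether the two partners, one intramolecular Diels–Alder reaction of an acyclic triene closes rings A and B together and sets the C5/C10 trans fusion under control of the preset C4 centre. The formyl activator is then excised.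

Key step: step 11

Remark: the target is read as (4R,5R,9S,10R)-18-acetoxylabda-8(17),13E-dien-15-oic acid (4-CH3 and 10-CH3 cis, 5-H and 9-H on the opposite face); the ligand enantiomer in step 3 is the one that gives the configuration drawn.

Step 1
Reactants: 1 2-methyl-2-vinyloxirane (racemic)
Product: 2 (E)-4-chloro-2-methylbut-2-en-1-ol
Conditions: TiCl4, CH2Cl2, −85 °C; aqueous work-up
Reagents that add atoms: titanium tetrachloride, Cl[Ti](Cl)(Cl)Cl
Why: Lewis-acid SN2′ opening of the vinyl epoxide, in which chloride adds to the vinyl terminus as the tertiary allylic C–O bond breaks, should give the (E)-chloro alcohol and erases the racemic centre.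

Step 2
Reactants: 2 (E)-4-chloro-2-methylbut-2-en-1-ol
Product: 3 tert-butyl{[(2E)-4-chloro-2-methylbut-2-en-1-yl]oxy}diphenylsilane
Conditions: TBDPSCl, imidazole, CH2Cl2, 0 °C → rt
Reagents that add atoms: tert-butyl(chloro)diphenylsilane, CC(C)(C)[Si](Cl)(c1ccccc1)c1ccccc1
Why: Imidazole-mediated silylation of the primary alcohol installs the bulky group that later distinguishes the two C4 substituents.

Step 3
Reactants: 3 tert-butyl{[(2E)-4-chloro-2-methylbut-2-en-1-yl]oxy}diphenylsilane; 4 1-bromo-3-chloropropane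
Product: 6 tert-butyl{[(2R)-5-chloro-2-ethenyl-2-methylpentyl]oxy}diphenylsilane, via 3-chloropropylmagnesium bromide 5 (not isolated)
Conditions: 4, Mg, Et2O, rt; then 3, copper thiophene-2-carboxylate (CuTC, 3 mol %), BINOL-derived N,N-bis(1-phenylethyl)phosphoramidite (3.3 mol %; axis and both centres of like configuration, handedness selected for the (2R) product), CH2Cl2, −78 °C
Reagents that add atoms: none
Why: Copper-catalysed asymmetric allylic alkylation (SN2′) delivers the alkyl group to the γ-carbon of the (E)-allyl chloride, the chiral ligand selecting one face of the trisubstituted olefin so that the quaternary C4 centre is set as R and the vinyl group (C5=C6) is unveiled.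

Step 4
Reactants: 7 tert-butyl(but-3-yn-1-yloxy)dimethylsilane
Product: 9 methyl (E)-5-[(tert-butyldimethylsilyl)oxy]-3-methylpent-2-enoate, via alkenyldimethylalane 8 (not isolated)
Conditions: Me3Al (2 equiv), Cp2ZrCl2 (20 mol %), CH2Cl2, 0 °C → rt; then ClCO2Me, 0 °C
Reagents that add atoms: trimethylaluminium, C[Al](C)C; methyl chloroformate, COC(=O)Cl
Why: Negishi zirconium-catalysed carboalumination is a syn addition (CH3 to the internal, Al to the terminal carbon) and the alkenylalane is acylated with retention, which fixes the 13E geometry.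

Step 5
Reactants: 9 methyl (E)-5-[(tert-butyldimethylsilyl)oxy]-3-methylpent-2-enoate
Product: 10 methyl (E)-5-bromo-3-methylpent-2-enoate
Conditions: Ph3PBr2, CH2Cl2, 0 °C → rt
Reagents that add atoms: dibromotriphenylphosphorane, BrP(Br)(c1ccccc1)(c1ccccc1)c1ccccc1
Why: Ph3PBr2 converts the primary silyl ether directly into the bromide (oxyphosphonium, SN2) without touching the enoate.

Step 6
Reactants: 10 methyl (E)-5-bromo-3-methylpent-2-enoate; 11 pentane-2,4-dione
Product: 12 methyl (E)-6-acetyl-3-methyl-7-oxooct-2-enoate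
Conditions: K2CO3, NaI (cat.), acetone, reflux
Reagents that add atoms: none
Why: C-Alkylation (SN2) of the soft potassium enolate of the 1,3-diketone by the primary bromide attaches the complete side chain to the future C9; no stereocentre is kept.

Step 7
Reactants: 12 methyl (E)-6-acetyl-3-methyl-7-oxooct-2-enoate
Product: 13 methyl (2E,6E)-6-acetyl-3-methyl-7-{[(trifluoromethyl)sulfonyl]oxy}octa-2,6-dienoate
Conditions: Tf2O, aqueous Me4NOH, hexanes, 5 °C (two phases)
Reagents that add atoms: trifluoromethanesulfonic anhydride, O=S(=O)(OS(=O)(=O)C(F)(F)F)C(F)(F)F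
Why: O-Triflation of the non-chelated tetraalkylammonium enolate, by analogy with counter-ion-controlled enol sulfonylation of β-dicarbonyl compounds, should place the triflate trans to the remaining acetyl group (E), the geometry that later puts the tether outside the diene.

Step 8
Reactants: 6 tert-butyl{[(2R)-5-chloro-2-ethenyl-2-methylpentyl]oxy}diphenylsilane; 13 methyl (2E,6E)-6-acetyl-3-methyl-7-{[(trifluoromethyl)sulfonyl]oxy}octa-2,6-dienoate
Product: 16 methyl (2E,6E,11R)-6-acetyl-11-({[tert-butyl(diphenyl)silyl]oxy}methyl)-3,7,11-trimethyltrideca-2,6,12-trienoate, via alkylmagnesium chloride 14 (not isolated), via alkylzinc chloride 15 (not isolated)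
Conditions: 6, Mg (activated), THF, reflux; ZnCl2, 0 °C; then 13, PdCl2(dppf) (5 mol %), THF, rt → 50 °C
Reagents that add atoms: none
Why: Negishi coupling of the primary alkylzinc reagent with the β-triflyloxy enone proceeds with retention of olefin geometry and tolerates ketone and ester, giving the tetrasubstituted (E)-enone with C1 trans to the acetyl group.

Step 9
Reactants: 16 methyl (2E,6E,11R)-6-acetyl-11-({[tert-butyl(diphenyl)silyl]oxy}methyl)-3,7,11-trimethyltrideca-2,6,12-trienoate; 17 acrolein
Product: 18 methyl (2E,6E,11R,12E)-6-acetyl-11-({[tert-butyl(diphenyl)silyl]oxy}methyl)-3,7,11-trimethyl-14-oxotetradeca-2,6,12-trienoate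
Conditions: second-generation Hoveyda–Grubbs catalyst (5 mol %), acrolein (5 equiv), CH2Cl2, 40 °C
Reagents that add atoms: none
Why: Olefin cross-metathesis engages only the monosubstituted vinyl group (the tetrasubstituted enone and trisubstituted enoate olefins are inert) and should give the (E)-enal, the activated C5=C6 dienophile.

Step 10
Reactants: 18 methyl (2E,6E,11R,12E)-6-acetyl-11-({[tert-butyl(diphenyl)silyl]oxy}methyl)-3,7,11-trimethyl-14-oxotetradeca-2,6,12-trienoate
Product: 19 methyl (2E,6E,11R,12E)-6-{1-[(tert-butyldimethylsilyl)oxy]ethenyl}-11-({[tert-butyl(diphenyl)silyl]oxy}methyl)-3,7,11-trimethyl-14-oxotetradeca-2,6,12-trienoate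
Conditions: TBSOTf, Et3N, CH2Cl2, −78 → 0 °C; used at once
Reagents that add atoms: tert-butyldimethylsilyl trifluoromethanesulfonate, CC(C)(C)[Si](C)(C)OS(=O)(=O)C(F)(F)F
Why: Soft enolisation of the methyl ketone at its methyl group (kinetic silyl enol ether formation) gives the cross-conjugated 2-silyloxy diene C7=C8–C9=C10, while the enal has no enolisable γ-hydrogen.

Step 11
Reactants: 19 methyl (2E,6E,11R,12E)-6-{1-[(tert-butyldimethylsilyl)oxy]ethenyl}-11-({[tert-butyl(diphenyl)silyl]oxy}methyl)-3,7,11-trimethyl-14-oxotetradeca-2,6,12-trienoate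
Product: 20 methyl (13E)-8-[(tert-butyldimethylsilyl)oxy]-18-{[tert-butyl(diphenyl)silyl]oxy}-6α-formyl-17-norlabda-8,13-dien-15-oate, (4R,5R,6S,10S)
Conditions: Me2AlCl (1.2 equiv), CH2Cl2 (0.01 M), −78 → −20 °C; NaHCO3 work-up
Reagents that add atoms: none
Why: Me2AlCl binds the aldehyde and lowers the LUMO of the (E)-enal, which undergoes a concerted but asynchronous intramolecular [4+2] cycloaddition with the electron-rich 2-silyloxy diene, C5–C10 bonding running ahead of C6–C7. The closest known reaction type is the Lewis-acid-promoted intramolecular Diels–Alder reaction of 1,3,9-decatrienes with a terminally activated dienophile, together with Lewis-acid Diels–Alder reactions of hindered 2-silyloxy dienes that build quaternary carbons. Ring B closes as the cyclohexene of the cycloaddition (boat-like six-centre array, both bonds formed on one face of each π partner), and ring A closes in the same event as the six-membered ring spanned by the C1–C4 tether once C5–C10 forms, the tether adopting a chair. C5 and C10 are set trans because the (E)-dienophile reacts through the endo transition state (aluminium-bound formyl under the diene, tether exo), and their absolute sense is controlled by C4: the large CH2OTBDPS group should sit anti to the incoming diene carbon and the small CH3 inside, so that the C4 and C10 methyl groups end up cis-diaxial; C6 (formyl trans to C4) is also set but is erased in step 12, and C9 stays sp2. The step needs endo over exo selectivity (secured by the Lewis acid and the E-enal), π-facial selectivity relative to C4 (secured by the size difference CH3 versus CH2OTBDPS) and the fused regiochemistry (secured by the tether and by the C9=C10 geometry that holds C1 outside the diene); high dilution suppresses intermolecular addition of the silyl enol ether to the aldehyde.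

Step 12
Reactants: 20 methyl (13E)-8-[(tert-butyldimethylsilyl)oxy]-18-{[tert-butyl(diphenyl)silyl]oxy}-6α-formyl-17-norlabda-8,13-dien-15-oate
Product: 21 methyl (13E)-8-[(tert-butyldimethylsilyl)oxy]-18-{[tert-butyl(diphenyl)silyl]oxy}-17-norlabda-8,13-dien-15-oate, (4R,5R,10S)
Conditions: RhCl(PPh3)3 (1.1 equiv), toluene, 110 °C
Reagents that add atoms: none
Why: Tsuji–Wilkinson decarbonylation (formyl C–H oxidative addition, CO extrusion, C–H reductive elimination) replaces CHO by H and turns C6 into the ring CH2; the tetrasubstituted enol ether and trisubstituted enoate do not interfere.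

Step 13
Reactants: 21 methyl (13E)-8-[(tert-butyldimethylsilyl)oxy]-18-{[tert-butyl(diphenyl)silyl]oxy}-17-norlabda-8,13-dien-15-oate
Product: 23 (13E)-18-hydroxy-8-oxo-17-norlabd-13-en-15-oic acid, (4R,5R,9R,10S), via keto alcohol methyl ester 22 (not isolated)
Conditions: TBAF (3 equiv), THF, 0 °C → rt; then LiOH, MeOH/H2O, 45 °C; 1 M HCl work-up
Reagents that add atoms: lithium hydroxide, [Li+].[OH-]
Why: Fluoride cleaves the silyl enol ether to the C8 ketone and the silyl ether to the primary alcohol, and hydroxide saponifies the methyl ester; C9, α to the ketone, equilibrates under base to the equatorial epimer (9β side chain, 9α-H), which sets the last stereocentre thermodynamically.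

Step 14
Reactants: 23 (13E)-18-hydroxy-8-oxo-17-norlabd-13-en-15-oic acid
Product: 24 (13E)-18-hydroxylabda-8(17),13-dien-15-oic acid, (4R,5R,9S,10R)
Conditions: Ph3PCH3Br (6 equiv), KOtBu (6 equiv), THF, 0 → 60 °C; acidic work-up
Reagents that add atoms: methyltriphenylphosphonium bromide, C[P+](c1ccccc1)(c1ccccc1)c1ccccc1.[Br-]
Why: Wittig methylenation converts the hindered C8 ketone into the exocyclic C8=C17 olefin; the carboxylate and alkoxide formed in the flask shield the enoate from conjugate attack and C9 is already the stable epimer.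

Step 15
Reactants: 24 (13E)-18-hydroxylabda-8(17),13-dien-15-oic acid
Product: 26 (13E)-18-acetoxylabda-8(17),13-dien-15-oic acid (target), via mixed acetic anhydride 25 (not isolated)
Conditions: Ac2O, pyridine, DMAP (cat.), CH2Cl2, rt; then H2O/THF, rt
Reagents that add atoms: acetic anhydride, CC(=O)OC(C)=O; water, O
Why: DMAP-catalysed acetylation esterifies the neopentyl primary alcohol, and the mixed anhydride formed at the carboxyl group is hydrolysed back to the acid on aqueous work-up.

Compound list
1 | 2-methyl-2-vinyloxirane (racemic) | C=CC1(C)CO1 | starting material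
2 | (E)-4-chloro-2-methylbut-2-en-1-ol | OC/C(C)=C/CCl | intermediate
3 | tert-butyl{[(2E)-4-chloro-2-methylbut-2-en-1-yl]oxy}diphenylsilane | CC(C)(C)[Si](OC/C(C)=C/CCl)(c1ccccc1)c1ccccc1 | intermediate
4 | 1-bromo-3-chloropropane | ClCCCBr | starting material
5 | 3-chloropropylmagnesium bromide | ClCCC[Mg]Br | intermediate
6 | tert-butyl{[(2R)-5-chloro-2-ethenyl-2-methylpentyl]oxy}diphenylsilane | C=C[C@](C)(CO[Si](c1ccccc1)(c1ccccc1)C(C)(C)C)CCCCl | intermediate
7 | tert-butyl(but-3-yn-1-yloxy)dimethylsilane | C#CCCO[Si](C)(C)C(C)(C)C | starting material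
8 | (E)-alkenyldimethylalane from 7 (CH3 and Al cis) | C[Al](C)/C=C(\C)CCO[Si](C)(C)C(C)(C)C | intermediate
9 | methyl (E)-5-[(tert-butyldimethylsilyl)oxy]-3-methylpent-2-enoate | COC(=O)/C=C(\C)CCO[Si](C)(C)C(C)(C)C | intermediate
10 | methyl (E)-5-bromo-3-methylpent-2-enoate | COC(=O)/C=C(\C)CCBr | intermediate
11 | pentane-2,4-dione | CC(=O)CC(C)=O | starting material
12 | methyl (E)-6-acetyl-3-methyl-7-oxooct-2-enoate | CC(=O)C(CC/C(C)=C/C(=O)OC)C(C)=O | intermediate
13 | methyl (2E,6E)-6-acetyl-3-methyl-7-{[(trifluoromethyl)sulfonyl]oxy}octa-2,6-dienoate | CC(=O)/C(CC/C(C)=C/C(=O)OC)=C(\C)OS(=O)(=O)C(F)(F)F | intermediate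
14 | [(4R)-4-({[tert-butyl(diphenyl)silyl]oxy}methyl)-4-methylhex-5-en-1-yl]magnesium chloride | C=C[C@](C)(CO[Si](c1ccccc1)(c1ccccc1)C(C)(C)C)CCC[Mg]Cl | intermediate
15 | [(4R)-4-({[tert-butyl(diphenyl)silyl]oxy}methyl)-4-methylhex-5-en-1-yl]zinc chloride | C=C[C@](C)(CO[Si](c1ccccc1)(c1ccccc1)C(C)(C)C)CCC[Zn]Cl | intermediate
16 | methyl (2E,6E,11R)-6-acetyl-11-({[tert-butyl(diphenyl)silyl]oxy}methyl)-3,7,11-trimethyltrideca-2,6,12-trienoate | CC(=O)/C(CC/C(C)=C/C(=O)OC)=C(\C)CCC[C@@](C)(CO[Si](c1ccccc1)(c1ccccc1)C(C)(C)C)C=C | intermediate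
17 | acrolein | C=CC=O | starting material
18 | methyl (2E,6E,11R,12E)-6-acetyl-11-({[tert-butyl(diphenyl)silyl]oxy}methyl)-3,7,11-trimethyl-14-oxotetradeca-2,6,12-trienoate | CC(=O)/C(CC/C(C)=C/C(=O)OC)=C(\C)CCC[C@@](C)(CO[Si](c1ccccc1)(c1ccccc1)C(C)(C)C)/C=C/C=O | intermediate
19 | methyl (2E,6E,11R,12E)-6-{1-[(tert-butyldimethylsilyl)oxy]ethenyl}-11-({[tert-butyl(diphenyl)silyl]oxy}methyl)-3,7,11-trimethyl-14-oxotetradeca-2,6,12-trienoate | C=C(O[Si](C)(C)C(C)(C)C)/C(CC/C(C)=C/C(=O)OC)=C(\C)CCC[C@@](C)(CO[Si](c1ccccc1)(c1ccccc1)C(C)(C)C)/C=C/C=O | intermediate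
20 | methyl (13E)-8-[(tert-butyldimethylsilyl)oxy]-18-{[tert-butyl(diphenyl)silyl]oxy}-6α-formyl-17-norlabda-8,13-dien-15-oate, (4R,5R,6S,10S), trans-fused | CC(C)(C)[Si](C)(C)OC1=C(CC/C(C)=C/C(=O)OC)[C@@]2(C)CCC[C@@](C)(CO[Si](c3ccccc3)(c3ccccc3)C(C)(C)C)[C@@H]2[C@@H](C=O)C1 | intermediate
21 | methyl (13E)-8-[(tert-butyldimethylsilyl)oxy]-18-{[tert-butyl(diphenyl)silyl]oxy}-17-norlabda-8,13-dien-15-oate, (4R,5R,10S) | CC(C)(C)[Si](C)(C)OC1=C(CC/C(C)=C/C(=O)OC)[C@@]2(C)CCC[C@@](C)(CO[Si](c3ccccc3)(c3ccccc3)C(C)(C)C)[C@@H]2CC1 | intermediate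
22 | methyl (13E)-18-hydroxy-8-oxo-17-norlabd-13-en-15-oate, (4R,5R,9R,10S) | O=C1CC[C@H]2[C@](C)(CO)CCC[C@]2(C)[C@H]1CC/C(C)=C/C(=O)OC | intermediate
23 | (13E)-18-hydroxy-8-oxo-17-norlabd-13-en-15-oic acid, (4R,5R,9R,10S) | O=C1CC[C@H]2[C@](C)(CO)CCC[C@]2(C)[C@H]1CC/C(C)=C/C(=O)O | intermediate
24 | (13E)-18-hydroxylabda-8(17),13-dien-15-oic acid, (4R,5R,9S,10R) | C=C1CC[C@H]2[C@](C)(CO)CCC[C@]2(C)[C@H]1CC/C(C)=C/C(=O)O | intermediate
25 | acetic (13E)-18-acetoxylabda-8(17),13-dien-15-oic anhydride | C=C1CC[C@H]2[C@](C)(COC(C)=O)CCC[C@]2(C)[C@H]1CC/C(C)=C/C(=O)OC(C)=O | intermediate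
26 | (13E)-18-acetoxylabda-8(17),13-dien-15-oic acid, (4R,5R,9S,10R); (E)-5-[(1S,4aR,5R,8aR)-5-(acetoxymethyl)-5,8a-dimethyl-2-methylidenedecahydronaphthalen-1-yl]-3-methylpent-2-enoic acid | C=C1CC[C@H]2[C@](C)(COC(C)=O)CCC[C@]2(C)[C@H]1CC/C(C)=C/C(=O)O | target

Total step count: 15.
Longest linear sequence: 12 steps (7 → 26, steps 4–15); the other branch (1 → 26) has 11.

Steps most likely to fail

Step 11 (key cycloaddition). The risks are weak π-facial discrimination between the CH3 and CH2OTBDPS faces at C4, leakage through the exo transition state to the cis-decalin, and Lewis-acid-induced intermolecular addition of the silyl enol ether to the aldehyde. The fallback replaces substrate control by auxiliary control; it sets out from 16 and comes back at 20. (S)-3-Acryloyl-4-benzyloxazolidin-2-one F1 would be made from (S)-4-benzyloxazolidin-2-one, n-BuLi and acryloyl chloride and joined to 16 by cross-metathesis (second-generation Hoveyda–Grubbs catalyst) to give the (E)-enoyl imide F2. TBSOTf/Et3N would give the silyl dienol ether F3. Me2AlCl (1.4 equiv, CH2Cl2, −78 → −30 °C) should then drive the same cycloaddition through the chelated s-cis imide, whose benzyl group screens the Cα-re face, to give the imide cycloadduct F4. LiBH4/MeOH (Et2O, 0 °C) would cleave the auxiliary to the 6α-hydroxymethyl compound F5, and Dess–Martin periodinane would return aldehyde 20.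

Step 7 (enol triflate geometry). The risk is loss of geometric control in the O-sulfonylation, which would place the triflate cis to the acetyl group and, after coupling, the tether inside the diene. The fallback fixes the geometry by syn-carbometalation; it sets out from chloride 6 (through Grignard 14) and bromide 10 and comes back at 16. But-2-ynoic acid would be converted (MeONHMe·HCl, EDC·HCl, Et3N) into N-methoxy-N-methylbut-2-ynamide F6. Grignard 14 with CuBr·SMe2 (THF, −78 °C) would add syn across F6 to give the alkenylcopper adduct F7, which iodine should trap with retention as the (Z)-α-iodo enamide F8. MeMgBr (THF, −78 °C) would give the (Z)-α-iodo enone F9. Negishi coupling of F9 with the alkylzinc bromide F10 (from 10, Zn dust, I2 cat., DMA, 80 °C) under PdCl2(dppf) would give 16.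

Step 12 (decarbonylation). The risk is slow CO extrusion at the hindered secondary formyl group, with β-hydride elimination to ring B olefins. The fallback removes the carbon as CO2 through a radical; it sets out from 20 and comes back at 21. Pinnick oxidation (NaClO2, NaH2PO4, 2-methylbut-2-ene, t-BuOH/H2O) would give the C6 carboxylic acid F11. DCC and N-hydroxypyridine-2-thione (CH2Cl2, dark) would give the Barton ester F12, and photolysis with t-BuSH (toluene, visible light) should replace the carboxyl group by hydrogen to give 21.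

Further compounds
F1 | step 11 | (S)-3-acryloyl-4-benzyloxazolidin-2-one | C=CC(=O)N1[C@@H](Cc2ccccc2)COC1=O
F2 | step 11 | (E)-enoyl imide from cross-metathesis of 16 with F1 | CC(=O)/C(CC/C(C)=C/C(=O)OC)=C(\C)CCC[C@@](C)(CO[Si](c1ccccc1)(c1ccccc1)C(C)(C)C)/C=C/C(=O)N1[C@@H](Cc2ccccc2)COC1=O
F3 | step 11 | silyl dienol ether of F2 | C=C(O[Si](C)(C)C(C)(C)C)/C(CC/C(C)=C/C(=O)OC)=C(\C)CCC[C@@](C)(CO[Si](c1ccccc1)(c1ccccc1)C(C)(C)C)/C=C/C(=O)N1[C@@H](Cc2ccccc2)COC1=O
F4 | step 11 | imide cycloadduct (acyl oxazolidinone at C6α, otherwise as 20) | CC(C)(C)[Si](C)(C)OC1=C(CC/C(C)=C/C(=O)OC)[C@@]2(C)CCC[C@@](C)(CO[Si](c3ccccc3)(c3ccccc3)C(C)(C)C)[C@@H]2[C@@H](C(=O)N4[C@@H](Cc5ccccc5)COC4=O)C1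
F5 | step 11 | 6α-hydroxymethyl compound (CH2OH in place of CHO of 20) | CC(C)(C)[Si](C)(C)OC1=C(CC/C(C)=C/C(=O)OC)[C@@]2(C)CCC[C@@](C)(CO[Si](c3ccccc3)(c3ccccc3)C(C)(C)C)[C@@H]2[C@@H](CO)C1
F6 | step 7 | N-methoxy-N-methylbut-2-ynamide | CC#CC(=O)N(C)OC
F7 | step 7 | alkenylcopper adduct (Cu cis to the tether) | CON(C)C(=O)/C([Cu])=C(\C)CCC[C@@](C)(CO[Si](c1ccccc1)(c1ccccc1)C(C)(C)C)C=C
F8 | step 7 | (2Z,7R)-7-({[tert-butyl(diphenyl)silyl]oxy}methyl)-2-iodo-N-methoxy-N,3,7-trimethylnona-2,8-dienamide | CON(C)C(=O)/C(I)=C(\C)CCC[C@@](C)(CO[Si](c1ccccc1)(c1ccccc1)C(C)(C)C)C=C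
F9 | step 7 | (3Z,8R)-8-({[tert-butyl(diphenyl)silyl]oxy}methyl)-3-iodo-4,8-dimethyldeca-3,9-dien-2-one | CC(=O)/C(I)=C(\C)CCC[C@@](C)(CO[Si](c1ccccc1)(c1ccccc1)C(C)(C)C)C=C
F10 | step 7 | [(3E)-5-methoxy-3-methyl-5-oxopent-3-en-1-yl]zinc bromide | COC(=O)/C=C(\C)CC[Zn]Br
F11 | step 12 | C6α carboxylic acid (CO2H in place of CHO of 20) | CC(C)(C)[Si](C)(C)OC1=C(CC/C(C)=C/C(=O)OC)[C@@]2(C)CCC[C@@](C)(CO[Si](c3ccccc3)(c3ccccc3)C(C)(C)C)[C@@H]2[C@@H](C(=O)O)C1
F12 | step 12 | Barton ester of F11 (2-thioxopyridin-1-yl ester) | CC(C)(C)[Si](C)(C)OC1=C(CC/C(C)=C/C(=O)OC)[C@@]2(C)CCC[C@@](C)(CO[Si](c3ccccc3)(c3ccccc3)C(C)(C)C)[C@@H]2[C@@H](C(=O)On4ccccc4=S)C1
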